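**Retrosynthetic overview**

1. Numbering: ring atoms C1 (the stereocentre) to C14, with C3=C4 (CO2Me on C4), C7=C8 and C11=C12; C15 is the side-chain carbon on C1 and C16 its methylene. The strategy rests on the C13–C14 segment of the 14-membered ring, the only CH2–CH2 pair that ends at an sp3 carbon (C1): C13/C14 are read as a former vinyl group on C1 and C12 as a former (Z)-alkenyl iodide.
2. Target ⇐ C15 ketone ⇐ C15 silyloxy carbinol; C15=C16 is put in last so that the cyclisation substrate carries a single terminal alkene.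
3. The only ring is formed in one step: hydroboration of the C1 vinyl group and B-alkyl Suzuki–Miyaura closure of C12–C13 on the acyclic (Z)-iodide.
4. Acyclic precursor ⇐ Still–Gennari olefination (C3=C4) of a C1–C3 aldehyde with a C4–C12 phosphonate that already holds the (E)-C7=C8 alkene and the (Z)-C12 iodide.
5. Aldehyde ⇐ chiral-phosphoric-acid-catalysed allylboration (C1–C15 bond, C1 set). Phosphonate ⇐ Johnson–Claisen rearrangement (C7=C8), Wittig iodo-olefination (C11=C12) and phosphonoacetate alkylation (C4–C5).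

Key step: step 18

Remark: 3-(tert-butyldimethylsilyloxy)propanal (14) and ethyltriphenylphosphonium iodide (19) are taken as commercial. The (R) enantiomer of the TRIP acid (3,3'-bis(2,4,6-triisopropylphenyl)-1,1'-binaphthyl-2,2'-diyl hydrogen phosphate) is taken to favour Re-face allyl transfer, so the (S) acid is specified for the Si-face addition needed here.

**Route**

Step 1
Reactants: 1 δ-valerolactone
Product: 2 2-methylhexane-2,6-diol
Conditions: MeMgBr (3 equiv), THF, 0 °C to rt; aq. NH4Cl
Reagents that add atoms: methylmagnesium bromide, C[Mg]Br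
Why: Double Grignard addition to the lactone carbonyl should give the tertiary carbinol and free the primary alcohol in one operation.

Step 2
Reactants: 2 2-methylhexane-2,6-diol
Product: 3 2-methyl-2,6-bis(triethylsilyloxy)hexane
Conditions: Et3SiOTf (2.4 equiv), 2,6-lutidine, CH2Cl2, −78 to 0 °C
Reagents that add atoms: triethylsilyl trifluoromethanesulfonate, CC[Si](CC)(CC)OS(=O)(=O)C(F)(F)F
Why: The silyl triflate is reactive enough to silylate the tertiary as well as the primary hydroxyl (silyl ether formation).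

Step 3
Reactants: 3 2-methyl-2,6-bis(triethylsilyloxy)hexane
Product: 4 5-methyl-5-(triethylsilyloxy)hexanal
Conditions: (COCl)2, DMSO, CH2Cl2, −78 to −40 °C; Et3N, −78 °C to rt
Reagents that add atoms: none
Why: Under Swern conditions an unhindered primary triethylsilyl ether is cleaved and oxidised in the same flask (Swern oxidation with oxidative desilylation), whereas the tertiary silyl ether is too hindered to be attacked.

Step 4
Reactants: 5 3-butyn-1-ol
Product: 6 (but-3-yn-1-yloxy)triethylsilane
Conditions: Et3SiCl, imidazole, CH2Cl2, 0 °C to rt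
Reagents that add atoms: chlorotriethylsilane, CC[Si](CC)(CC)Cl
Why: Routine silylation of a primary alcohol; the triethylsilyl group is chosen because this ether (the later C3 oxygen) can be oxidised directly in step 9.

Step 5
Reactants: 6 (but-3-yn-1-yloxy)triethylsilane
Product: 7 (E)-4,4,5,5-tetramethyl-2-[4-(triethylsilyloxy)but-1-en-1-yl]-1,3,2-dioxaborolane
Conditions: pinacolborane, Cp2Zr(H)Cl (5 mol %), Et3N (10 mol %), neat, 60 °C
Reagents that add atoms: pinacolborane, CC1(C)OBOC1(C)C
Why: Zirconium-catalysed syn-hydroboration of a terminal alkyne places boron on the terminal carbon and should give the (E)-alkenylboronate only.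

Step 6
Reactants: 7 (E)-4,4,5,5-tetramethyl-2-[4-(triethylsilyloxy)but-1-en-1-yl]-1,3,2-dioxaborolane
Product: 9 (E)-4,4,5,5-tetramethyl-2-[5-(triethylsilyloxy)pent-2-en-1-yl]-1,3,2-dioxaborolane, via lithium chloromethyl borate complex 8 (not isolated)
Conditions: BrCH2Cl, n-BuLi, THF, −78 °C to rt
Reagents that add atoms: bromochloromethane, ClCBr
Why: Matteson homologation: chloromethyllithium made in the flask adds to boron and the alkenyl group migrates with loss of chloride, which inserts one CH2 and leaves the (E)-alkene untouched.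

Step 7
Reactants: 4 5-methyl-5-(triethylsilyloxy)hexanal; 9 (E)-4,4,5,5-tetramethyl-2-[5-(triethylsilyloxy)pent-2-en-1-yl]-1,3,2-dioxaborolane
Product: 11 (3S,4R)-8-methyl-8-(triethylsilyloxy)-3-[2-(triethylsilyloxy)ethyl]non-1-en-4-ol, via pinacol borate ester 10 (not isolated)
Conditions: (S)-TRIP (5 mol %), 4 Å MS, toluene, −30 °C; aqueous work-up
Reagents that add atoms: none
Why: Chiral-phosphoric-acid-catalysed allylboration through a closed chair (Zimmerman–Traxler) transition state: the (E)-boronate holds its γ-substituent equatorial and so gives the anti product, and the (S)-acid, bound to the boronate oxygen and the formyl hydrogen, should direct attack to the Si face of the aldehyde, which sets C1 as S (and C15 as R, a centre that is destroyed later).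

Step 8
Reactants: 11 (3S,4R)-8-methyl-8-(triethylsilyloxy)-3-[2-(triethylsilyloxy)ethyl]non-1-en-4-ol
Product: 12 (3S,4R)-8-methyl-4,8-bis(triethylsilyloxy)-3-[2-(triethylsilyloxy)ethyl]non-1-ene
Conditions: Et3SiOTf, 2,6-lutidine, CH2Cl2, −78 °C
Reagents that add atoms: triethylsilyl trifluoromethanesulfonate, CC[Si](CC)(CC)OS(=O)(=O)C(F)(F)F
Why: Silyl triflate silylation of the hindered secondary C15 hydroxyl masks it as the carbinol ether that is carried through the ring closure.

Step 9
Reactants: 12 (3S,4R)-8-methyl-4,8-bis(triethylsilyloxy)-3-[2-(triethylsilyloxy)ethyl]non-1-ene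
Product: 13 (3S,4R)-3-ethenyl-8-methyl-4,8-bis(triethylsilyloxy)nonanal
Conditions: (COCl)2, DMSO, CH2Cl2, −78 to −40 °C; Et3N, −78 °C to rt
Reagents that add atoms: none
Why: Swern oxidation with oxidative desilylation should act only on the primary triethylsilyl ether (secondary and tertiary ethers are too hindered) and gives the C3 aldehyde, in which C1 is β to the carbonyl and cannot epimerise.

Step 10
Reactants: 14 3-(tert-butyldimethylsilyloxy)propanal
Product: 15 (±)-5-(tert-butyldimethylsilyloxy)-2-methylpent-1-en-3-ol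
Conditions: CH2=C(CH3)MgBr, THF, −78 to 0 °C
Reagents that add atoms: isopropenylmagnesium bromide, C=C(C)[Mg]Br
Why: Grignard addition to the aldehyde gives the 2-methyl allylic alcohol needed for the Claisen step; its stereocentre is consumed there.

Step 11
Reactants: 15 (±)-5-(tert-butyldimethylsilyloxy)-2-methylpent-1-en-3-ol
Product: 17 ethyl (E)-7-(tert-butyldimethylsilyloxy)-4-methylhept-4-enoate, via mixed ketene acetal 16 (not isolated)
Conditions: CH3C(OEt)3, EtCO2H (cat.), 140 °C, EtOH distilled off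
Reagents that add atoms: triethyl orthoacetate, CC(OCC)(OCC)OCC
Why: Johnson–Claisen rearrangement through a chair transition state with the carbinol substituent equatorial (an axial position would clash with the 2-methyl group) should give the (E)-trisubstituted C7=C8 alkene.

Step 12
Reactants: 17 ethyl (E)-7-(tert-butyldimethylsilyloxy)-4-methylhept-4-enoate
Product: 18 (E)-7-(tert-butyldimethylsilyloxy)-4-methylhept-4-enal
Conditions: iBu2AlH (1.05 equiv), CH2Cl2, −78 °C; MeOH, aq. potassium sodium tartrate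
Reagents that add atoms: none
Why: Partial ester reduction: the tetrahedral aluminium hemiacetal is stable at −78 °C and releases the C11 aldehyde only on work-up.

Step 13
Reactants: 18 (E)-7-(tert-butyldimethylsilyloxy)-4-methylhept-4-enal; 19 ethyltriphenylphosphonium iodide
Product: 23 tert-butyl{[(3E,7Z)-8-iodo-4-methylnona-3,7-dien-1-yl]oxy}dimethylsilane, via ethylidenetriphenylphosphorane 20 (not isolated), via (1-iodoethyl)triphenylphosphonium iodide 21 (not isolated), via (1-iodoethylidene)triphenylphosphorane 22 (not isolated)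
Conditions: 19, n-BuLi, THF, 0 °C to rt; I2, −78 °C; NaN(SiMe3)2, −20 °C; then 18, −78 to −20 °C
Reagents that add atoms: iodine, II
Why: Wittig iodo-olefination (Stork–Zhao type): the non-stabilised α-iodo ylide reacts under kinetic control and is known to place iodine cis to the aldehyde-derived chain, which gives the (Z)-C11=C12 iodoalkene.

Step 14
Reactants: 23 tert-butyl{[(3E,7Z)-8-iodo-4-methylnona-3,7-dien-1-yl]oxy}dimethylsilane
Product: 24 (3E,7Z)-8-iodo-4-methylnona-3,7-dien-1-ol
Conditions: Bu4NF, THF, 0 °C to rt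
Reagents that add atoms: none
Why: Fluoride cleavage of the silyl ether; the alkenyl iodide and both alkenes are inert to fluoride.

Step 15
Reactants: 24 (3E,7Z)-8-iodo-4-methylnona-3,7-dien-1-ol
Product: 25 (2Z,6E)-2,9-diiodo-6-methylnona-2,6-diene
Conditions: I2, PPh3, imidazole, CH2Cl2, 0 °C to rt
Reagents that add atoms: iodine, II
Why: Appel-type iodination: the alkoxyphosphonium ion is displaced by iodide in an SN2 step at the primary carbon C5.

Step 16
Reactants: 25 (2Z,6E)-2,9-diiodo-6-methylnona-2,6-diene; 26 methyl bis(2,2,2-trifluoroethyl)phosphonoacetate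
Product: 27 methyl (5E,9Z)-2-[bis(2,2,2-trifluoroethoxy)phosphoryl]-10-iodo-6-methylundeca-5,9-dienoate
Conditions: 26 (2 equiv), NaH, DMF, 0 °C; then 25, rt
Reagents that add atoms: none
Why: C-alkylation of the stabilised phosphonoacetate anion by the primary iodide (SN2) forms C4–C5; the alkenyl iodide cannot react in this mode and the excess of 26 should limit double alkylation.

Step 17
Reactants: 27 methyl (5E,9Z)-2-[bis(2,2,2-trifluoroethoxy)phosphoryl]-10-iodo-6-methylundeca-5,9-dienoate; 13 (3S,4R)-3-ethenyl-8-methyl-4,8-bis(triethylsilyloxy)nonanal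
Product: 28 methyl (2Z,5S,6R)-5-ethenyl-2-[(3E,7Z)-8-iodo-4-methylnona-3,7-dien-1-yl]-10-methyl-6,10-bis(triethylsilyloxy)undec-2-enoate
Conditions: 27, KN(SiMe3)2, 18-crown-6, THF, −78 °C; then 13
Reagents that add atoms: none
Why: Still–Gennari olefination: the electron-poor trifluoroethyl phosphonate with a crown-complexed potassium counter-ion eliminates fast from the kinetic adduct, so the ester should end up cis to C2, the C3=C4 geometry of the target.

Step 18
Reactants: 28 methyl (2Z,5S,6R)-5-ethenyl-2-[(3E,7Z)-8-iodo-4-methylnona-3,7-dien-1-yl]-10-methyl-6,10-bis(triethylsilyloxy)undec-2-enoate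
Product: 30 methyl (1Z,4R,7Z,11E)-7,11-dimethyl-4-[(1R)-5-methyl-1,5-bis(triethylsilyloxy)hexyl]cyclotetradeca-1,7,11-triene-1-carboxylate, via B-alkyl-9-BBN adduct 29 (not isolated)
Conditions: 9-BBN-H, THF, 0 °C to rt; H2O; then slow addition to PdCl2(dppf) (20 mol %), AsPh3, Cs2CO3, DMF/THF/H2O, 50 °C, high dilution (about 2 mM)
Reagents that add atoms: none
Why: 9-BBN-H adds anti-Markovnikov to the C13=C14 vinyl group, the only monosubstituted alkene (the three trisubstituted alkenes and the ester react far more slowly, and C15 is held as a silyloxy carbinol so that no 1,1-disubstituted alkene competes), which puts boron on C13. Zerovalent palladium formed from PdCl2(dppf) inserts into the (Z)-C12–I bond, the base-activated B-alkyl borate transfers C13 to palladium, and reductive elimination forms C12–C13. The closest known reaction type is the intramolecular B-alkyl Suzuki–Miyaura macrocyclisation of a 9-BBN adduct onto an alkenyl iodide. The 14-membered ring is closed by this sp3–sp2 cross-coupling, that is by reductive elimination from a 15-membered palladacycle, and slow addition at high dilution should favour it over oligomerisation. No stereocentre is formed and C1 is untouched; the C11=C12 alkene stays Z because oxidative addition and reductive elimination are stereoretentive, and the absence of radicals and strong base leaves the (Z)-C3=C4 enoate and the (E)-C7=C8 alkene as they are. AsPh3 together with the wide-bite-angle dppf ligand should speed transmetalation and reductive elimination relative to β-hydride elimination of the alkylpalladium intermediate.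

Step 19
Reactants: 30 methyl (1Z,4R,7Z,11E)-7,11-dimethyl-4-[(1R)-5-methyl-1,5-bis(triethylsilyloxy)hexyl]cyclotetradeca-1,7,11-triene-1-carboxylate
Product: 31 methyl (1Z,4R,7Z,11E)-4-[(1R)-1,5-dihydroxy-5-methylhexyl]-7,11-dimethylcyclotetradeca-1,7,11-triene-1-carboxylate
Conditions: HF·pyridine, pyridine, THF, 0 °C to rt
Reagents that add atoms: none
Why: Fluoride cleaves both triethylsilyl ethers, and the buffered non-basic medium should keep the freed C15 hydroxyl from attacking the methyl ester.

Step 20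
Reactants: 31 methyl (1Z,4R,7Z,11E)-4-[(1R)-1,5-dihydroxy-5-methylhexyl]-7,11-dimethylcyclotetradeca-1,7,11-triene-1-carboxylate
Product: 32 methyl (1Z,4R,7Z,11E)-4-(5-hydroxy-5-methylhexanoyl)-7,11-dimethylcyclotetradeca-1,7,11-triene-1-carboxylate
Conditions: Dess–Martin periodinane, NaHCO3, CH2Cl2, 0 °C
Reagents that add atoms: none
Why: Dess–Martin oxidation converts the secondary C15 carbinol to the ketone while the tertiary alcohol cannot be oxidised, and the buffered near-neutral conditions should leave C1, now α to the ketone, unepimerised.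

Step 21
Reactants: 32 methyl (1Z,4R,7Z,11E)-4-(5-hydroxy-5-methylhexanoyl)-7,11-dimethylcyclotetradeca-1,7,11-triene-1-carboxylate
Product: 33 methyl (1Z,4R,7Z,11E)-4-(6-hydroxy-6-methylhept-1-en-2-yl)-7,11-dimethylcyclotetradeca-1,7,11-triene-1-carboxylate (CNP0326472.1)
Conditions: Zn, CH2Br2, TiCl4, THF/CH2Cl2, 0 °C to rt
Reagents that add atoms: dibromomethane, BrCBr
Why: Takai–Lombardo methylenation: the weakly basic titanium–zinc methylene reagent converts enolisable, hindered ketones into 1,1-disubstituted alkenes without epimerising the α-centre and does not attack esters, the free tertiary hydroxyl only consuming some reagent.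

**Compound list**

1 | δ-valerolactone | O=C1CCCCO1 | starting material
2 | 2-methylhexane-2,6-diol | CC(C)(O)CCCCO | intermediate
3 | 2-methyl-2,6-bis(triethylsilyloxy)hexane | CC[Si](CC)(CC)OCCCCC(C)(C)O[Si](CC)(CC)CC | intermediate
4 | 5-methyl-5-(triethylsilyloxy)hexanal | CC[Si](CC)(CC)OC(C)(C)CCCC=O | intermediate
5 | 3-butyn-1-ol | C#CCCO | starting material
6 | (but-3-yn-1-yloxy)triethylsilane | C#CCCO[Si](CC)(CC)CC | intermediate
7 | (E)-4,4,5,5-tetramethyl-2-[4-(triethylsilyloxy)but-1-en-1-yl]-1,3,2-dioxaborolane | CC[Si](CC)(CC)OCC/C=C/B1OC(C)(C)C(C)(C)O1 | intermediate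
8 | lithium (chloromethyl)[(E)-4-(triethylsilyloxy)but-1-en-1-yl](pinacolato)borate (not isolated) | [Li+].ClC[B-]1(/C=C/CCO[Si](CC)(CC)CC)OC(C)(C)C(C)(C)O1 | intermediate
9 | (E)-4,4,5,5-tetramethyl-2-[5-(triethylsilyloxy)pent-2-en-1-yl]-1,3,2-dioxaborolane | CC[Si](CC)(CC)OCC/C=C/CB1OC(C)(C)C(C)(C)O1 | intermediate
10 | 4,4,5,5-tetramethyl-2-{[(3S,4R)-8-methyl-8-(triethylsilyloxy)-3-[2-(triethylsilyloxy)ethyl]non-1-en-4-yl]oxy}-1,3,2-dioxaborolane (not isolated) | C=C[C@H](CCO[Si](CC)(CC)CC)[C@H](OB1OC(C)(C)C(C)(C)O1)CCCC(C)(C)O[Si](CC)(CC)CC | intermediate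
11 | (3S,4R)-8-methyl-8-(triethylsilyloxy)-3-[2-(triethylsilyloxy)ethyl]non-1-en-4-ol | C=C[C@H](CCO[Si](CC)(CC)CC)[C@H](O)CCCC(C)(C)O[Si](CC)(CC)CC | intermediate
12 | (3S,4R)-8-methyl-4,8-bis(triethylsilyloxy)-3-[2-(triethylsilyloxy)ethyl]non-1-ene | C=C[C@H](CCO[Si](CC)(CC)CC)[C@H](O[Si](CC)(CC)CC)CCCC(C)(C)O[Si](CC)(CC)CC | intermediate
13 | (3S,4R)-3-ethenyl-8-methyl-4,8-bis(triethylsilyloxy)nonanal | C=C[C@H](CC=O)[C@H](O[Si](CC)(CC)CC)CCCC(C)(C)O[Si](CC)(CC)CC | intermediate
14 | 3-(tert-butyldimethylsilyloxy)propanal | O=CCCO[Si](C)(C)C(C)(C)C | starting material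
15 | (±)-5-(tert-butyldimethylsilyloxy)-2-methylpent-1-en-3-ol | C=C(C)C(O)CCO[Si](C)(C)C(C)(C)C | intermediate
16 | (±)-5-(tert-butyldimethylsilyloxy)-3-[(1-ethoxyethenyl)oxy]-2-methylpent-1-ene (not isolated) | C=C(OCC)OC(CCO[Si](C)(C)C(C)(C)C)C(C)=C | intermediate
17 | ethyl (E)-7-(tert-butyldimethylsilyloxy)-4-methylhept-4-enoate | CCOC(=O)CC/C(C)=C/CCO[Si](C)(C)C(C)(C)C | intermediate
18 | (E)-7-(tert-butyldimethylsilyloxy)-4-methylhept-4-enal | O=CCC/C(C)=C/CCO[Si](C)(C)C(C)(C)C | intermediate
19 | ethyltriphenylphosphonium iodide | CC[P+](c1ccccc1)(c1ccccc1)c1ccccc1.[I-] | starting material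
20 | ethylidenetriphenylphosphorane (not isolated) | CC=P(c1ccccc1)(c1ccccc1)c1ccccc1 | intermediate
21 | (1-iodoethyl)triphenylphosphonium iodide (not isolated) | CC(I)[P+](c1ccccc1)(c1ccccc1)c1ccccc1.[I-] | intermediate
22 | (1-iodoethylidene)triphenylphosphorane (not isolated) | CC(I)=P(c1ccccc1)(c1ccccc1)c1ccccc1 | intermediate
23 | tert-butyl{[(3E,7Z)-8-iodo-4-methylnona-3,7-dien-1-yl]oxy}dimethylsilane | C/C(I)=C/CC/C(C)=C/CCO[Si](C)(C)C(C)(C)C | intermediate
24 | (3E,7Z)-8-iodo-4-methylnona-3,7-dien-1-ol | C/C(I)=C/CC/C(C)=C/CCO | intermediate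
25 | (2Z,6E)-2,9-diiodo-6-methylnona-2,6-diene | C/C(I)=C/CC/C(C)=C/CCI | intermediate
26 | methyl bis(2,2,2-trifluoroethyl)phosphonoacetate | COC(=O)CP(=O)(OCC(F)(F)F)OCC(F)(F)F | starting material
27 | methyl (5E,9Z)-2-[bis(2,2,2-trifluoroethoxy)phosphoryl]-10-iodo-6-methylundeca-5,9-dienoate (racemic) | COC(=O)C(CC/C=C(\C)CC/C=C(/C)I)P(=O)(OCC(F)(F)F)OCC(F)(F)F | intermediate
28 | methyl (2Z,5S,6R)-5-ethenyl-2-[(3E,7Z)-8-iodo-4-methylnona-3,7-dien-1-yl]-10-methyl-6,10-bis(triethylsilyloxy)undec-2-enoate | C=C[C@H](C/C=C(\C(=O)OC)CC/C=C(\C)CC/C=C(/C)I)[C@H](O[Si](CC)(CC)CC)CCCC(C)(C)O[Si](CC)(CC)CC | intermediate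
29 | methyl (2Z,5R,6R)-5-[2-(9-borabicyclo[3.3.1]nonan-9-yl)ethyl]-2-[(3E,7Z)-8-iodo-4-methylnona-3,7-dien-1-yl]-10-methyl-6,10-bis(triethylsilyloxy)undec-2-enoate (not isolated) | C1CCC2CCCC1B2CC[C@H](C/C=C(\C(=O)OC)CC/C=C(\C)CC/C=C(/C)I)[C@H](O[Si](CC)(CC)CC)CCCC(C)(C)O[Si](CC)(CC)CC | intermediate
30 | methyl (1Z,4R,7Z,11E)-7,11-dimethyl-4-[(1R)-5-methyl-1,5-bis(triethylsilyloxy)hexyl]cyclotetradeca-1,7,11-triene-1-carboxylate | CC[Si](CC)(CC)O[C@H](CCCC(C)(C)O[Si](CC)(CC)CC)[C@H]1C/C=C(\C(=O)OC)CC/C=C(\C)CC/C=C(/C)CC1 | intermediate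
31 | methyl (1Z,4R,7Z,11E)-4-[(1R)-1,5-dihydroxy-5-methylhexyl]-7,11-dimethylcyclotetradeca-1,7,11-triene-1-carboxylate | O[C@H](CCCC(C)(C)O)[C@H]1C/C=C(\C(=O)OC)CC/C=C(\C)CC/C=C(/C)CC1 | intermediate
32 | methyl (1Z,4R,7Z,11E)-4-(5-hydroxy-5-methylhexanoyl)-7,11-dimethylcyclotetradeca-1,7,11-triene-1-carboxylate | CC(C)(O)CCCC(=O)[C@H]1C/C=C(\C(=O)OC)CC/C=C(\C)CC/C=C(/C)CC1 | intermediate
33 | methyl (1Z,4R,7Z,11E)-4-(6-hydroxy-6-methylhept-1-en-2-yl)-7,11-dimethylcyclotetradeca-1,7,11-triene-1-carboxylate (CNP0326472.1) | C=C(CCCC(C)(C)O)[C@H]1C/C=C(\C(=O)OC)CC/C=C(\C)CC/C=C(/C)CC1 | target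

**Step count and risks**

Total step count: 21. Longest linear sequence: 12 steps (14 → 33, steps 10–21).

Steps most likely to fail:

Step 18 (ring closure). Intermolecular coupling may outrun ring closure, or the alkylborane may be lost by protodeboronation or by β-hydride elimination at the alkylpalladium stage. Fallback: the C12–C13 bond is closed from an isolated C13 electrophile by an alkylzinc (Negishi) macrocyclisation instead of through the borane. Setting out from 28, 9-BBN-H in THF followed by NaBO3·4H2O should oxidise adduct 29 to the C13 primary alcohol F1. I2, PPh3 and imidazole should give the C13 primary iodide F2. Activated Zn dust (BrCH2CH2Br, Me3SiCl) in THF/DMA at 35 °C should insert only into the sp3 C–I bond and give the C13 alkylzinc iodide F3. Slow addition of this solution to Pd2(dba)3/P(2-furyl)3 in THF/DMA at 50 °C under high dilution should close the ring and return to the route at 30.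

Step 16 (phosphonate alkylation). SN2 at the homoallylic iodide may be slow compared with base-induced loss of trifluoroethoxide from the phosphonate and with double alkylation. Fallback: the carbon–carbon bond is made on the robust methyl phosphonate and the phosphorus esters are exchanged afterwards. Setting out from 25, trimethyl phosphonoacetate with NaH in DMF should give the dimethyl phosphonate F4. Me3SiBr and pyridine in CH2Cl2 should give the bis(trimethylsilyl) phosphonate F5. (COCl)2 with catalytic DMF should give the phosphonic dichloride F6. CF3CH2OH and Et3N in CH2Cl2 at 0 °C should then return to the route at 27.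

Step 21 (methylenation). The hindered ketone may enolise toward C1, which would erode the only stereocentre, or methylenation may stay incomplete because the free hydroxyl ties up the reagent. Fallback: the methylene is introduced by a two-stage Peterson olefination with a weakly basic organocerium reagent. Setting out from 32, Me3SiCH2Li/CeCl3 in THF at −78 °C (one extra equivalent for the hydroxyl) should add to the ketone and give the β-hydroxysilane F7 as a mixture at C15. HF·pyridine in THF at 0 °C should then promote elimination and return to the route at 33.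

**Further compounds**

F1 | step 18 | methyl (2Z,5S,6R)-5-(2-hydroxyethyl)-2-[(3E,7Z)-8-iodo-4-methylnona-3,7-dien-1-yl]-10-methyl-6,10-bis(triethylsilyloxy)undec-2-enoate | OCC[C@H](C/C=C(\C(=O)OC)CC/C=C(\C)CC/C=C(/C)I)[C@H](O[Si](CC)(CC)CC)CCCC(C)(C)O[Si](CC)(CC)CC
F2 | step 18 | methyl (2Z,5S,6R)-5-(2-iodoethyl)-2-[(3E,7Z)-8-iodo-4-methylnona-3,7-dien-1-yl]-10-methyl-6,10-bis(triethylsilyloxy)undec-2-enoate | ICC[C@H](C/C=C(\C(=O)OC)CC/C=C(\C)CC/C=C(/C)I)[C@H](O[Si](CC)(CC)CC)CCCC(C)(C)O[Si](CC)(CC)CC
F3 | step 18 | {2-[(3S,4R)-analogue of F2 at C13]ethyl}zinc iodide, the C13 alkylzinc iodide derived from F2 | I[Zn]CC[C@H](C/C=C(\C(=O)OC)CC/C=C(\C)CC/C=C(/C)I)[C@H](O[Si](CC)(CC)CC)CCCC(C)(C)O[Si](CC)(CC)CC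
F4 | step 16 | methyl (5E,9Z)-2-(dimethoxyphosphoryl)-10-iodo-6-methylundeca-5,9-dienoate | COC(=O)C(CC/C=C(\C)CC/C=C(/C)I)P(=O)(OC)OC
F5 | step 16 | methyl (5E,9Z)-2-[bis(trimethylsilyloxy)phosphoryl]-10-iodo-6-methylundeca-5,9-dienoate | COC(=O)C(CC/C=C(\C)CC/C=C(/C)I)P(=O)(O[Si](C)(C)C)O[Si](C)(C)C
F6 | step 16 | methyl (5E,9Z)-2-(dichlorophosphoryl)-10-iodo-6-methylundeca-5,9-dienoate | COC(=O)C(CC/C=C(\C)CC/C=C(/C)I)P(=O)(Cl)Cl
F7 | step 21 | methyl (1Z,4R,7Z,11E)-4-[2,6-dihydroxy-6-methyl-1-(trimethylsilyl)heptan-2-yl]-7,11-dimethylcyclotetradeca-1,7,11-triene-1-carboxylate (mixture at the carbinol carbon) | C[Si](C)(C)CC(O)(CCCC(C)(C)O)[C@H]1C/C=C(\C(=O)OC)CC/C=C(\C)CC/C=C(/C)CC1
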